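**Strategy.** Everything rests on cutting the O–C(CH3)2 bond of the eight-membered oxocine ring: the tertiary ether carbon with its two methyl groups is a masked prenyl cation. The precursor is therefore the open 3-prenylflavone, with a free 2'-OH on ring B and a prenyl group on C3 of the pyranone ring. An acid-catalysed Markovnikov hydroalkoxylation then closes the last ring and sets the gem-dimethyl ether in one isomerisation without by-products. It exploits that O2' is the only oxygen able to trap the C3'' cation as a neutral ether across the rigid C3=C2–C1'=C2' unit, while C6' is meta to both ring-B oxygens. The precursor is built by Claisen–Schmidt condensation, oxidative cyclisation and C3-lithiation/prenylation.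

Key step: step 7

Remark: flavone numbering is used (pyranone ring C: O1, C2, C3, C4; ring A: C5–C8; ring B: C1'–C6'; prenyl chain C1''–C3''). The target has no stereocentre, so only the E geometry of 5 and the racemic nature of 6 need be stated.

**Step 1**
Reactants: 1 2',6'-dihydroxy-4'-methoxyacetophenone
Product: 2 1-[2-hydroxy-4-methoxy-6-(methoxymethoxy)phenyl]ethanone
Conditions: MOMCl (1.05 equiv), i-Pr2NEt, CH2Cl2, 0 °C to rt
Reagents that add atoms: chloromethyl methyl ether (MOMCl), COCCl
Why: O-alkylation of a phenol (MOM protection); once one MOM ether is formed, the remaining phenol is held in a hydrogen bond to the ketone carbonyl and is much less nucleophilic, so one equivalent should stop at the mono-ether.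

**Step 2**
Reactants: 3 2,4-dihydroxybenzaldehyde
Product: 4 2,4-bis(methoxymethoxy)benzaldehyde
Conditions: MOMCl (2.6 equiv), i-Pr2NEt, CH2Cl2, 0 °C to 40 °C
Reagents that add atoms: chloromethyl methyl ether (MOMCl), COCCl
Why: Twofold MOM protection of phenols; excess reagent and gentle warming should also alkylate the 2-OH that is hydrogen-bonded to the aldehyde.

**Step 3**
Reactants: 2 1-[2-hydroxy-4-methoxy-6-(methoxymethoxy)phenyl]ethanone; 4 2,4-bis(methoxymethoxy)benzaldehyde
Product: 5 (E)-3-[2,4-bis(methoxymethoxy)phenyl]-1-[2-hydroxy-4-methoxy-6-(methoxymethoxy)phenyl]prop-2-en-1-one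
Conditions: KOH, EtOH/H2O, rt
Reagents that add atoms: none
Why: Claisen–Schmidt condensation of a methyl ketone with a non-enolisable aldehyde; E1cB loss of water gives the conjugated E-enone, and the MOM acetals are stable to base.

**Step 4**
Reactants: 5 (E)-3-[2,4-bis(methoxymethoxy)phenyl]-1-[2-hydroxy-4-methoxy-6-(methoxymethoxy)phenyl]prop-2-en-1-one
Product: 7 2-[2,4-bis(methoxymethoxy)phenyl]-7-methoxy-5-(methoxymethoxy)-4H-chromen-4-one, via racemic flavanone 6 (not isolated)
Conditions: I2 (1.2 equiv), pyridine, 95 °C
Reagents that add atoms: none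
Why: Oxidative cyclisation of a 2'-hydroxychalcone: base-mediated 6-endo oxa-Michael closure gives flavanone 6, whose enol is iodinated at C3 and loses HI to pyridine to give the flavone, while the basic medium keeps the three MOM acetals intact.

**Step 5**
Reactants: 7 2-[2,4-bis(methoxymethoxy)phenyl]-7-methoxy-5-(methoxymethoxy)-4H-chromen-4-one; 8 prenyl bromide (1-bromo-3-methylbut-2-ene)
Product: 10 2-[2,4-bis(methoxymethoxy)phenyl]-7-methoxy-5-(methoxymethoxy)-3-(3-methylbut-2-en-1-yl)-4H-chromen-4-one, via 3-lithioflavone 9 (not isolated)
Conditions: LDA (1.3 equiv), THF, −78 °C; then 8, −78 to 0 °C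
Reagents that add atoms: none
Why: Directed C3-lithiation of a flavone (the metalation used to convert flavones into flavonols): LDA removes the only vinylic proton, next to the coordinating C4 carbonyl, and vinyl-lithium 9 is alkylated by SN2 attack at the primary carbon of the allylic bromide, so the linear prenyl group is expected.

**Step 6**
Reactants: 10 2-[2,4-bis(methoxymethoxy)phenyl]-7-methoxy-5-(methoxymethoxy)-3-(3-methylbut-2-en-1-yl)-4H-chromen-4-one
Product: 11 2-(2,4-dihydroxyphenyl)-5-hydroxy-7-methoxy-3-(3-methylbut-2-en-1-yl)-4H-chromen-4-one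
Conditions: 3 M HCl/MeOH (1:10), 45 °C, stopped at full MOM loss
Reagents that add atoms: none
Why: Acid-catalysed acetal exchange (MOM cleavage) with methanol as acceptor; at this acid strength and temperature, oxocarbenium formation from the three aryl MOM acetals should be much faster than protonation of the trisubstituted alkene.

**Step 7**
Reactants: 11 2-(2,4-dihydroxyphenyl)-5-hydroxy-7-methoxy-3-(3-methylbut-2-en-1-yl)-4H-chromen-4-one
Product: 12 cyclointegrin
Conditions: p-TsOH·H2O (0.3 equiv), (CH2Cl)2, 0.005 M, 70 °C
Reagents that add atoms: none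
Why: Protonation of the trisubstituted alkene of the 3-prenyl group at C2'' gives the tertiary C3'' carbocation, which is captured by the 2'-OH oxygen of ring B; loss of the proton forms the O–C(CH3)2 bond and regenerates the acid (Markovnikov intramolecular hydroalkoxylation). The closest known reaction is the acid-catalysed cyclisation of ortho-prenylphenols to 2,2-dimethylchromans, here extended by two ring atoms. The oxocine ring closes in an 8-endo-trig mode (both former alkene carbons lie in the ring), helped by the fact that four of its eight atoms (C3, C2, C1', C2') are sp2 atoms already held cis by the pyranone C2=C3 bond and the arene. No stereocentre is formed. The selectivity needed is O- over C-capture and O2' over every other nucleophile: the 5-OH and 4'-OH cannot reach the cation, C6' is meta to both ring-B oxygens and so is not activated for a seven-membered Friedel–Crafts closure, and capture by the C4 carbonyl oxygen gives only a charged 4-alkoxyflavylium ion that cannot lose a proton and reverts. High dilution suppresses intermolecular prenyl transfer to the electron-rich rings, and the reversibility of the off-path events should let the material collect in the neutral cyclic ether.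

**Compound list**

1 | 2',6'-dihydroxy-4'-methoxyacetophenone | CC(=O)c1c(O)cc(OC)cc1O | starting material
2 | 1-[2-hydroxy-4-methoxy-6-(methoxymethoxy)phenyl]ethanone | CC(=O)c1c(O)cc(OC)cc1OCOC | intermediate
3 | 2,4-dihydroxybenzaldehyde | O=Cc1ccc(O)cc1O | starting material
4 | 2,4-bis(methoxymethoxy)benzaldehyde | COCOc1ccc(C=O)c(OCOC)c1 | intermediate
5 | (E)-3-[2,4-bis(methoxymethoxy)phenyl]-1-[2-hydroxy-4-methoxy-6-(methoxymethoxy)phenyl]prop-2-en-1-one | COCOc1ccc(/C=C/C(=O)c2c(O)cc(OC)cc2OCOC)c(OCOC)c1 | intermediate
6 | (±)-2-[2,4-bis(methoxymethoxy)phenyl]-7-methoxy-5-(methoxymethoxy)chroman-4-one (racemic flavanone, not isolated) | COCOc1ccc(C2CC(=O)c3c(OCOC)cc(OC)cc3O2)c(OCOC)c1 | intermediate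
7 | 2-[2,4-bis(methoxymethoxy)phenyl]-7-methoxy-5-(methoxymethoxy)-4H-chromen-4-one | COCOc1ccc(-c2cc(=O)c3c(OCOC)cc(OC)cc3o2)c(OCOC)c1 | intermediate
8 | prenyl bromide (1-bromo-3-methylbut-2-ene) | CC(C)=CCBr | starting material
9 | 3-lithio derivative of flavone 7 (lithium on C3, not isolated) | [Li]c1c(-c2ccc(OCOC)cc2OCOC)oc2cc(OC)cc(OCOC)c2c1=O | intermediate
10 | 2-[2,4-bis(methoxymethoxy)phenyl]-7-methoxy-5-(methoxymethoxy)-3-(3-methylbut-2-en-1-yl)-4H-chromen-4-one | COCOc1ccc(-c2oc3cc(OC)cc(OCOC)c3c(=O)c2CC=C(C)C)c(OCOC)c1 | intermediate
11 | 2-(2,4-dihydroxyphenyl)-5-hydroxy-7-methoxy-3-(3-methylbut-2-en-1-yl)-4H-chromen-4-one | COc1cc(O)c2c(=O)c(CC=C(C)C)c(-c3ccc(O)cc3O)oc2c1 | intermediate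
12 | cyclointegrin (5,4'-dihydroxy-7-methoxyflavone with C3 and O2' bridged as C3–CH2–CH2–C(CH3)2–O2') | COc1cc(O)c2c(=O)c3c(oc2c1)-c1ccc(O)cc1OC(C)(C)CC3 | target

**Step count.** Total: 7 steps. Longest linear sequence: 6 steps (steps 1, 3, 4, 5, 6, 7).

**Steps most likely to fail**

Step 7. The cation may be consumed by intermolecular prenyl transfer to the electron-rich rings, by hydration on work-up, or by re-opening of the ether, faster than the eight-membered ring closes. The fallback makes the closure irreversible and kinetically controlled. It sets out from 11. N-(Phenylselanyl)phthalimide with catalytic camphorsulfonic acid in CH2Cl2 at high dilution and −20 °C should form a seleniranium ion on the prenyl alkene, which O2' opens at the tertiary carbon to give the racemic phenylselanyl oxocine F1. Tributyltin hydride/AIBN in toluene at 80 °C should then remove the selenium by radical reduction, and the sequence comes back to the route at 12.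

Step 5. Metalation may occur at the wrong site, the 3-lithio species may ring-open to an ynone phenoxide, or alkylation of the hindered vinyl-lithium may be slow. The fallback attaches the prenyl group before ring C exists. It sets out from 2 and 4. Pinnick oxidation of 4 (NaClO2, NaH2PO4, 2-methyl-2-butene, t-BuOH/H2O) should give 2,4-bis(methoxymethoxy)benzoic acid F2. EDC·HCl/DMAP esterification with phenol 2 should give the aryl ester F3. Baker–Venkataraman rearrangement (KOH, pyridine, 50 °C) should give the 1,3-diketone F4. C-Alkylation of its central carbon with 8 (K2CO3, acetone, rt) should give the racemic 2-prenyl-1,3-diketone F5. Methanolic HCl at 45 °C should then bring about cyclodehydration to the pyranone (the free ring-A phenol closes before the ring-B acetals are lost) and cleavage of the three MOM groups in one operation, and the sequence comes back to the route at 11.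

Step 6. While the acetals are cleaved, the protonated alkene may add methanol or O2', giving mixtures of alkene, methyl ether and cyclised material. The fallback removes the alkene before deprotection. It sets out from 10. Mukaiyama hydration (Co(acac)2, PhSiH3, O2, i-PrOH, rt) should give the tertiary alcohol F6. Aqueous HCl/THF at 45 °C should remove the MOM groups to give the tetrol F7. p-TsOH in toluene with 4 Å molecular sieves at 80 °C and high dilution should ionise the tertiary alcohol to the same C3'' cation and close the ether by dehydration, and the sequence comes back to the route at 12.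

**Further compounds**

F1 | step 7 | (±)-phenylselanyl oxocine (cyclointegrin carrying PhSe on the ring CH next to the C(CH3)2 carbon) | COc1cc(O)c2c(=O)c3c(oc2c1)-c1ccc(O)cc1OC(C)(C)C([Se]c1ccccc1)C3
F2 | step 5 | 2,4-bis(methoxymethoxy)benzoic acid | COCOc1ccc(C(=O)O)c(OCOC)c1
F3 | step 5 | 2-acetyl-5-methoxy-3-(methoxymethoxy)phenyl 2,4-bis(methoxymethoxy)benzoate | CC(=O)c1c(OC(=O)c2ccc(OCOC)cc2OCOC)cc(OC)cc1OCOC
F4 | step 5 | 1-[2,4-bis(methoxymethoxy)phenyl]-3-[2-hydroxy-4-methoxy-6-(methoxymethoxy)phenyl]propane-1,3-dione | COCOc1ccc(C(=O)CC(=O)c2c(O)cc(OC)cc2OCOC)c(OCOC)c1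
F5 | step 5 | (±)-1-[2,4-bis(methoxymethoxy)phenyl]-3-[2-hydroxy-4-methoxy-6-(methoxymethoxy)phenyl]-2-(3-methylbut-2-en-1-yl)propane-1,3-dione | COCOc1ccc(C(=O)C(CC=C(C)C)C(=O)c2c(O)cc(OC)cc2OCOC)c(OCOC)c1
F6 | step 6 | 2-[2,4-bis(methoxymethoxy)phenyl]-3-(3-hydroxy-3-methylbutyl)-7-methoxy-5-(methoxymethoxy)-4H-chromen-4-one | COCOc1ccc(-c2oc3cc(OC)cc(OCOC)c3c(=O)c2CCC(C)(C)O)c(OCOC)c1
F7 | step 6 | 2-(2,4-dihydroxyphenyl)-5-hydroxy-3-(3-hydroxy-3-methylbutyl)-7-methoxy-4H-chromen-4-one | COc1cc(O)c2c(=O)c(CCC(C)(C)O)c(-c3ccc(O)cc3O)oc2c1
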